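**Retrosynthetic overview**
- C2–N bond last: azide conjugate addition/N2 loss on the naphthoquinone. The quinone (ring B) is unveiled just before by oxidative demethylation.
- C9=C10: Horner–Wadsworth–Emmons union of a chain lactol-acid with an aryl β-ketophosphonate.
- Key step: the lactone C–O bond (C9 acyl to O5), formed by a catalytic enantioselective desymmetrising δ-lactonisation of a meso trihydroxy diacid. It fixes the absolute configuration of all seven stereocentres and differentiates the two termini.
- The meso diacid is built two-directionally: bis-allylic carbinol, double anti-hydroboration, double (Z)-crotylboration, double ozonolysis/oxidation.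
- Ring order: benzenoid ring A by Diels–Alder onto benzoquinone (ring B carried as its dimethyl ether) and aromatised; the temporary δ-lactone ring in the key step (opened again after reduction); quinone ring B last.

Assumption: the target is the (2R,3S,4S,5S,6S,7S,8R,9E) acid encoded by the SMILES; the catalyst enantiomer in step 8 is the one that delivers 16, and both enantiomers are equally available.

**Step 1**
Reactants: 1 methacrolein; 2 isopropenylmagnesium bromide
Product: 3 2,4-dimethylpenta-1,4-dien-3-ol
Conditions: THF, −78 → 0 °C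
Reagents that add atoms: none
Why: Grignard 1,2-addition to the enal carbonyl gives the bis-allylic carbinol; the carbinol carbon bears two identical isopropenyl groups, so no stereocentre arises.

**Step 2**
Reactants: 3 2,4-dimethylpenta-1,4-dien-3-ol
Product: 4 {[(2,4-dimethylpenta-1,4-dien-3-yl)oxy]methyl}benzene
Conditions: NaH, BnBr, Bu4NI (cat.), THF, 0 °C → rt
Reagents that add atoms: benzyl bromide, BrCc1ccccc1
Why: Williamson etherification protects the future C5 oxygen as a benzyl ether that survives hydroboration, oxidation and ozonolysis and is removed later by neutral hydrogenolysis.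

**Step 3**
Reactants: 4 {[(2,4-dimethylpenta-1,4-dien-3-yl)oxy]methyl}benzene
Product: 6 (2R,3s,4S)-3-(benzyloxy)-2,4-dimethylpentane-1,5-diol, via bis(9-BBN) adduct 5 (not isolated)
Conditions: 9-BBN (3 equiv), THF, 0 °C → rt; then NaOH (aq.), H2O2, 0 °C → rt
Reagents that add atoms: hydrogen peroxide, OO; 9-borabicyclo[3.3.1]nonane, B1C2CCCC1CCC2 (boron and ring carbons stay only in 5)
Why: Two-directional Still–Barrish hydroboration–oxidation: the bulky borane adds anti-Markovnikov to each 1,1-disubstituted alkene from the face set by the allylic C–O stereocentre (A(1,3)-minimised conformer), which gives the anti relationship on both sides (meso anti,anti diol), and the C–B bonds are oxidised with retention.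

**Step 4**
Reactants: 6 (2R,3s,4S)-3-(benzyloxy)-2,4-dimethylpentane-1,5-diol
Product: 8 (2R,3r,4S)-3-(benzyloxy)-2,4-dimethylpentanedial, via bis(alkoxysulfonium) salt 7 (not isolated)
Conditions: (COCl)2, DMSO, CH2Cl2, −78 °C; then Et3N, −78 → −20 °C; used crude
Reagents that add atoms: dimethyl sulfoxide, CS(C)=O (sulfur and its methyl groups stay only in 7)
Why: Swern oxidation activates both primary alcohols at once, so the 1,5-diol goes to the dialdehyde without lactol over-oxidation, and the low temperature keeps the α-methyl centres intact.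

**Step 5**
Reactants: 8 (2R,3r,4S)-3-(benzyloxy)-2,4-dimethylpentanedial; 9 (Z)-crotylboronic acid pinacol ester
Product: 10 (3R,4S,5S,6s,7R,8R,9S)-6-(benzyloxy)-3,5,7,9-tetramethylundeca-1,10-diene-4,8-diol
Conditions: 9 (2.6 equiv), toluene, 4 Å MS, −78 °C → rt, 48 h
Reagents that add atoms: none
Why: Two-directional allylboration through closed chair (Zimmerman–Traxler-type) transition states: the (Z)-crotyl geometry gives the syn methyl/hydroxyl relationship, and the intrinsic anti-Felkin preference of (Z)-crotylboronates toward α-methyl aldehydes (the Felkin chair suffers a syn-pentane clash) gives the anti relationship to the existing methyl at both termini, so the meso heptad forms and minor diastereomers are removed by chromatography.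

**Step 6**
Reactants: 10 (3R,4S,5S,6s,7R,8R,9S)-6-(benzyloxy)-3,5,7,9-tetramethylundeca-1,10-diene-4,8-diol
Product: 13 (2R,3S,4R,5s,6S,7R,8S)-5-(benzyloxy)-3,7-dihydroxy-2,4,6,8-tetramethylnonanedioic acid, via bis-ozonide 11 (not isolated), via meso dialdehyde 12 (not isolated)
Conditions: O3, CH2Cl2, −78 °C; Me2S, −78 °C → rt; then NaClO2, NaH2PO4, H2O2, MeCN/H2O, 0 °C → rt
Reagents that add atoms: ozone, [O-][O+]=O; sodium chlorite, [Na+].[O-]Cl=O
Why: Ozonolysis cleaves both vinyl groups and buffered Pinnick oxidation takes the β-hydroxy aldehydes straight to the acids without epimerising the α-centres or touching the secondary alcohols.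

**Step 7**
Reactants: 13 (2R,3S,4R,5s,6S,7R,8S)-5-(benzyloxy)-3,7-dihydroxy-2,4,6,8-tetramethylnonanedioic acid
Product: 14 (2R,3S,4S,5r,6R,7R,8S)-3,5,7-trihydroxy-2,4,6,8-tetramethylnonanedioic acid
Conditions: H2 (1 atm), Pd(OH)2/C, MeOH, rt; filtrate treated at once with i-Pr2NEt (2.2 equiv) and kept as the bis-ammonium salt
Reagents that add atoms: none
Why: Hydrogenolysis frees the C5 hydroxyl under neutral conditions, and storage as the dicarboxylate salt prevents spontaneous (racemic) lactonisation of the meso δ-hydroxy diacid.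

**Step 8**
Reactants: 14 (2R,3S,4S,5r,6R,7R,8S)-3,5,7-trihydroxy-2,4,6,8-tetramethylnonanedioic acid
Product: 16 (2R,3S,4R)-3-hydroxy-4-[(2R,3S,4R,5S)-4-hydroxy-3,5-dimethyl-6-oxooxan-2-yl]-2-methylpentanoic acid, via mixed pivalic anhydride 15 (not isolated)
Conditions: BTM [benzotetramisole, 10 mol%; the enantiomer that gives the drawn configuration of 16], Piv2O (1.2 equiv), i-Pr2NEt, CH2Cl2 (0.01 M), −40 → 0 °C
Reagents that add atoms: pivalic anhydride, CC(C)(C)C(=O)OC(=O)C(C)(C)C (pivaloyl group stays only in 15)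
Why: Proposed new method: a catalytic enantioselective desymmetrising δ-lactonisation of a meso hydroxy diacid through a chiral acyl-isothiouronium ion — pivalic anhydride activates either enantiotopic carboxyl reversibly as the mixed anhydride, acyl transfer to the isothiourea gives two equilibrating diastereomeric acyl-isothiouronium ions whose carbonyl is locked syn-coplanar to sulfur (1,5 S···O contact) with one face blocked by the catalyst phenyl group, and because the α-methyl centres of the two arms have opposite configuration the tethered C5 hydroxyl can reach the open face in a chair-like 6-exo-trig transition state only from one arm, which for the chosen catalyst enantiomer is the one with the (S)-configured α-carbon (Curtin–Hammett), so the new acyl C–O bond fixes the absolute configuration of all seven stereocentres and differentiates the termini; the closest known reaction types are the isothiourea/pivalic anhydride asymmetric esterification used for kinetic resolution of racemic α-branched carboxylic acids and chiral acyl-transfer desymmetrisations of meso diols.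

**Step 9**
Reactants: 16 (2R,3S,4R)-3-hydroxy-4-[(2R,3S,4R,5S)-4-hydroxy-3,5-dimethyl-6-oxooxan-2-yl]-2-methylpentanoic acid
Product: 17 (2R,3S,4R)-3-hydroxy-4-[(2S,3S,4R,5S)-4,6-dihydroxy-3,5-dimethyloxan-2-yl]-2-methylpentanoic acid
Conditions: i-Bu2AlH (4.5 equiv), CH2Cl2/THF, −78 °C
Reagents that add atoms: none
Why: Partial reduction of the δ-lactone stops at the tetrahedral aluminium hemiacetal at −78 °C, while the carboxylic acid is carried as its aluminium carboxylate, which is not reduced at this temperature.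

**Step 10**
Reactants: 18 3-methylbut-3-en-2-one
Product: 19 tert-butyldimethyl[(3-methylbuta-1,3-dien-2-yl)oxy]silane
Conditions: TBSOTf, Et3N, CH2Cl2, 0 °C
Reagents that add atoms: tert-butyldimethylsilyl trifluoromethanesulfonate, CC(C)(C)[Si](C)(C)OS(=O)(=O)C(F)(F)F
Why: Soft enolisation and O-silylation of the only enolisable position (the methyl group) gives the 2-silyloxy diene.

**Step 11**
Reactants: 19 tert-butyldimethyl[(3-methylbuta-1,3-dien-2-yl)oxy]silane; 20 1,4-benzoquinone
Product: 22 tert-butyl[(5,8-dimethoxy-3-methyl-1,4-dihydronaphthalen-2-yl)oxy]dimethylsilane, via Diels–Alder adduct 21 (not isolated)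
Conditions: toluene, rt; then K2CO3, Me2SO4, acetone, reflux (N2)
Reagents that add atoms: dimethyl sulfate, COS(=O)(=O)OC
Why: Diels–Alder cycloaddition builds ring A on the quinone (symmetrical dienophile, so no regiochemical issue), then base-mediated enolisation of the ene-dione to the hydroquinone and Williamson O-methylation lock ring B as its dimethyl ether.

**Step 12**
Reactants: 22 tert-butyl[(5,8-dimethoxy-3-methyl-1,4-dihydronaphthalen-2-yl)oxy]dimethylsilane
Product: 24 5,8-dimethoxy-3-methylnaphthalen-2-ol, via naphthyl silyl ether 23 (not isolated)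
Conditions: DDQ (1.05 equiv), toluene, rt; then Bu4NF, AcOH, THF, 0 °C
Reagents that add atoms: none
Why: DDQ dehydrogenation (hydride abstraction from the doubly benzylic/allylic CH2) aromatises ring A, and fluoride then cleaves the aryl silyl ether.

**Step 13**
Reactants: 24 5,8-dimethoxy-3-methylnaphthalen-2-ol; 25 2-(diethoxyphosphoryl)propanoic acid
Product: 27 diethyl [1-(2-hydroxy-5,8-dimethoxy-3-methylnaphthalen-1-yl)-1-oxopropan-2-yl]phosphonate, via acid chloride 26 (not isolated)
Conditions: 25, (COCl)2, DMF (cat.), CH2Cl2, 0 °C → rt; then 24, TiCl4, ClCH2CH2Cl, 0 → 40 °C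
Reagents that add atoms: oxalyl chloride, O=C(Cl)C(Cl)=O (chlorine stays only in 26)
Why: TiCl4-mediated ortho-selective Friedel–Crafts (Fries-type) acylation of the titanium naphthoxide goes to C1, the only free ortho position and the most nucleophilic α-position of the 2-naphthol.

**Step 14**
Reactants: 17 (2R,3S,4R)-3-hydroxy-4-[(2S,3S,4R,5S)-4,6-dihydroxy-3,5-dimethyloxan-2-yl]-2-methylpentanoic acid; 27 diethyl [1-(2-hydroxy-5,8-dimethoxy-3-methylnaphthalen-1-yl)-1-oxopropan-2-yl]phosphonate
Product: 28 (2R,3S,4S,5S,6S,7S,8R,9E)-3,5,7-trihydroxy-11-(2-hydroxy-5,8-dimethoxy-3-methylnaphthalen-1-yl)-2,4,6,8,10-pentamethyl-11-oxoundec-9-enoic acid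
Conditions: LiCl, i-Pr2NEt, MeCN, 0 °C → rt; work-up at pH 4–5, 0 °C
Reagents that add atoms: none
Why: Horner–Wadsworth–Emmons olefination under Masamune–Roush conditions on the open hydroxy-aldehyde tautomer of the lactol: reversible addition and syn-elimination of the stabilised lithium-chelated phosphonate favour the (E)-trisubstituted enone, and the mild amine base leaves the α-stereocentre and the carboxylate untouched.

**Step 15**
Reactants: 28 (2R,3S,4S,5S,6S,7S,8R,9E)-3,5,7-trihydroxy-11-(2-hydroxy-5,8-dimethoxy-3-methylnaphthalen-1-yl)-2,4,6,8,10-pentamethyl-11-oxoundec-9-enoic acid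
Product: 29 (2R,3S,4S,5S,6S,7S,8R,9E)-3,5,7-trihydroxy-11-(2-hydroxy-3-methyl-5,8-dioxo-5,8-dihydronaphthalen-1-yl)-2,4,6,8,10-pentamethyl-11-oxoundec-9-enoic acid
Conditions: (NH4)2Ce(NO3)6 (2.5 equiv), MeCN/H2O, 0 °C, 10 min; NaHCO3 quench
Reagents that add atoms: water, O
Why: Oxidative demethylation of the para-dimethoxy ring (two one-electron oxidations, water addition, loss of methanol) gives the 1,4-quinone; the acyl-substituted naphthol ring cannot form a quinone, and the short cold exposure spares the hydroxy acid and enone.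

**Step 16**
Reactants: 29 (2R,3S,4S,5S,6S,7S,8R,9E)-3,5,7-trihydroxy-11-(2-hydroxy-3-methyl-5,8-dioxo-5,8-dihydronaphthalen-1-yl)-2,4,6,8,10-pentamethyl-11-oxoundec-9-enoic acid
Product: 30 (2R,3S,4S,5S,6S,7S,8R,9E)-11-(6-amino-2-hydroxy-3-methyl-5,8-dioxo-5,8-dihydronaphthalen-1-yl)-3,5,7-trihydroxy-2,4,6,8,10-pentamethyl-11-oxoundec-9-enoic acid (CNP0287228.1)
Conditions: NaN3 (3 equiv), AcOH, THF/H2O, rt, dark
Reagents that add atoms: sodium azide, [Na+].[N-]=[N+]=[N-]
Why: Michael addition of azide to the quinone followed by loss of N2 (internal redox of the azidohydroquinone) forms the C–N bond directly as the aminoquinone; attack goes to the carbon β to the carbonyl peri to the acyl group, because the ring A hydroxyl is para to the ring-fusion carbon bearing the other carbonyl and deactivates it.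

**Compound list**
1 | methacrolein (2-methylprop-2-enal) | C=C(C)C=O | starting material
2 | isopropenylmagnesium bromide | C=C(C)[Mg]Br | starting material
3 | 2,4-dimethylpenta-1,4-dien-3-ol | C=C(C)C(O)C(C)=C | intermediate
4 | {[(2,4-dimethylpenta-1,4-dien-3-yl)oxy]methyl}benzene | C=C(C)C(OCc1ccccc1)C(C)=C | intermediate
5 | 9,9'-[(2R,3s,4S)-3-(benzyloxy)-2,4-dimethylpentane-1,5-diyl]bis(9-borabicyclo[3.3.1]nonane) | B1(C2CCCC1CCC2)C[C@H](C)[C@H](OCc1ccccc1)[C@H](C)CB1C2CCCC1CCC2 | intermediate (not isolated)
6 | (2R,3s,4S)-3-(benzyloxy)-2,4-dimethylpentane-1,5-diol (meso, anti,anti) | OC[C@H](C)[C@H](OCc1ccccc1)[C@H](C)CO | intermediate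
7 | {[(2R,3s,4S)-3-(benzyloxy)-2,4-dimethylpentane-1,5-diyl]bis(oxy)}bis(dimethylsulfonium) dichloride | C[S+](C)OC[C@H](C)[C@H](OCc1ccccc1)[C@H](C)CO[S+](C)C.[Cl-].[Cl-] | intermediate (not isolated)
8 | (2R,3r,4S)-3-(benzyloxy)-2,4-dimethylpentanedial (meso) | O=C[C@H](C)[C@H](OCc1ccccc1)[C@H](C)C=O | intermediate
9 | (Z)-crotylboronic acid pinacol ester, 2-[(2Z)-but-2-en-1-yl]-4,4,5,5-tetramethyl-1,3,2-dioxaborolane | C/C=C\CB1OC(C)(C)C(C)(C)O1 | starting material
10 | (3R,4S,5S,6s,7R,8R,9S)-6-(benzyloxy)-3,5,7,9-tetramethylundeca-1,10-diene-4,8-diol (meso) | C=C[C@@H](C)[C@H](O)[C@H](C)[C@H](OCc1ccccc1)[C@H](C)[C@H](O)[C@@H](C)C=C | intermediate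
11 | bis-ozonide of 10: both vinyl groups converted into 1,2,4-trioxolan-3-yl groups, chain stereocentres as in 10, ozonide carbons unassigned | C1OC(OO1)[C@@H](C)[C@H](O)[C@H](C)[C@H](OCc1ccccc1)[C@H](C)[C@H](O)[C@@H](C)C1OCOO1 | intermediate (not isolated)
12 | (2R,3S,4R,5s,6S,7R,8S)-5-(benzyloxy)-3,7-dihydroxy-2,4,6,8-tetramethylnonanedial (meso) | O=C[C@@H](C)[C@H](O)[C@H](C)[C@H](OCc1ccccc1)[C@H](C)[C@H](O)[C@@H](C)C=O | intermediate (not isolated)
13 | (2R,3S,4R,5s,6S,7R,8S)-5-(benzyloxy)-3,7-dihydroxy-2,4,6,8-tetramethylnonanedioic acid (meso) | OC(=O)[C@@H](C)[C@H](O)[C@H](C)[C@H](OCc1ccccc1)[C@H](C)[C@H](O)[C@@H](C)C(=O)O | intermediate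
14 | (2R,3S,4S,5r,6R,7R,8S)-3,5,7-trihydroxy-2,4,6,8-tetramethylnonanedioic acid (meso; handled as bis(diisopropylethylammonium) salt) | OC(=O)[C@@H](C)[C@H](O)[C@H](C)[C@H](O)[C@H](C)[C@H](O)[C@@H](C)C(=O)O | intermediate
15 | mixed pivalic anhydride of 14 at the carboxyl next to the (S)-configured α-carbon (the arm that cyclises) | CC(C)(C)C(=O)OC(=O)[C@@H](C)[C@H](O)[C@H](C)[C@H](O)[C@H](C)[C@H](O)[C@@H](C)C(=O)O | intermediate (not isolated)
16 | (2R,3S,4R)-3-hydroxy-4-[(2R,3S,4R,5S)-4-hydroxy-3,5-dimethyl-6-oxooxan-2-yl]-2-methylpentanoic acid | O=C1[C@@H](C)[C@H](O)[C@H](C)[C@H](O1)[C@H](C)[C@H](O)[C@@H](C)C(=O)O | intermediate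
17 | (2R,3S,4R)-3-hydroxy-4-[(2S,3S,4R,5S)-4,6-dihydroxy-3,5-dimethyloxan-2-yl]-2-methylpentanoic acid (anomeric mixture at ring C6) | OC1[C@@H](C)[C@H](O)[C@H](C)[C@H](O1)[C@H](C)[C@H](O)[C@@H](C)C(=O)O | intermediate
18 | 3-methylbut-3-en-2-one | CC(=O)C(C)=C | starting material
19 | tert-butyldimethyl[(3-methylbuta-1,3-dien-2-yl)oxy]silane | C=C(C)C(=C)O[Si](C)(C)C(C)(C)C | intermediate
20 | 1,4-benzoquinone | O=C1C=CC(=O)C=C1 | starting material
21 | cis-6-[(tert-butyldimethylsilyl)oxy]-7-methyl-4a,5,8,8a-tetrahydronaphthalene-1,4-dione (racemic, one enantiomer drawn) | O=C1C=CC(=O)[C@@H]2CC(O[Si](C)(C)C(C)(C)C)=C(C)C[C@H]12 | intermediate (not isolated)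
22 | tert-butyl[(5,8-dimethoxy-3-methyl-1,4-dihydronaphthalen-2-yl)oxy]dimethylsilane | COc1ccc(OC)c2c1CC(O[Si](C)(C)C(C)(C)C)=C(C)C2 | intermediate
23 | tert-butyl[(5,8-dimethoxy-3-methylnaphthalen-2-yl)oxy]dimethylsilane | COc1ccc(OC)c2cc(O[Si](C)(C)C(C)(C)C)c(C)cc12 | intermediate (not isolated)
24 | 5,8-dimethoxy-3-methylnaphthalen-2-ol | COc1ccc(OC)c2cc(O)c(C)cc12 | intermediate
25 | 2-(diethoxyphosphoryl)propanoic acid (racemic) | CCOP(=O)(OCC)C(C)C(=O)O | starting material
26 | 2-(diethoxyphosphoryl)propanoyl chloride (racemic) | CCOP(=O)(OCC)C(C)C(=O)Cl | intermediate (not isolated)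
27 | diethyl [1-(2-hydroxy-5,8-dimethoxy-3-methylnaphthalen-1-yl)-1-oxopropan-2-yl]phosphonate (racemic) | CCOP(=O)(OCC)C(C)C(=O)c1c(O)c(C)cc2c(OC)ccc(OC)c12 | intermediate
28 | (2R,3S,4S,5S,6S,7S,8R,9E)-3,5,7-trihydroxy-11-(2-hydroxy-5,8-dimethoxy-3-methylnaphthalen-1-yl)-2,4,6,8,10-pentamethyl-11-oxoundec-9-enoic acid | C/C(=C\[C@@H](C)[C@H](O)[C@H](C)[C@H](O)[C@H](C)[C@H](O)[C@@H](C)C(=O)O)C(=O)c1c(O)c(C)cc2c(OC)ccc(OC)c12 | intermediate
29 | (2R,3S,4S,5S,6S,7S,8R,9E)-3,5,7-trihydroxy-11-(2-hydroxy-3-methyl-5,8-dioxo-5,8-dihydronaphthalen-1-yl)-2,4,6,8,10-pentamethyl-11-oxoundec-9-enoic acid | C/C(=C\[C@@H](C)[C@H](O)[C@H](C)[C@H](O)[C@H](C)[C@H](O)[C@@H](C)C(=O)O)C(=O)c1c(O)c(C)cc2c1C(=O)C=CC2=O | intermediate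
30 | (2R,3S,4S,5S,6S,7S,8R,9E)-11-(6-amino-2-hydroxy-3-methyl-5,8-dioxo-5,8-dihydronaphthalen-1-yl)-3,5,7-trihydroxy-2,4,6,8,10-pentamethyl-11-oxoundec-9-enoic acid (CNP0287228.1) | C/C(=C\[C@@H](C)[C@H](O)[C@H](C)[C@H](O)[C@H](C)[C@H](O)[C@@H](C)C(=O)O)C(=O)c1c(O)c(C)cc2c1C(=O)C=C(N)C2=O | target

**Step count and risks**
Total: 16 steps. Longest linear sequence: 12 steps (steps 1–9, then 14–16); the arene branch (steps 10–13) is 4 steps.

Most likely to fail, first: step 5. Both termini must react anti-Felkin under substrate control alone, and any leakage compounds (about 5:1 per terminus leaves roughly 70% of the meso isomer). The fallback sets out from dialdehyde 8 and comes back at diol 10 with reagent control added. Dialdehyde 8 is treated at −78 °C with 1.0 equiv of (Z)-crotyldiisopinocampheylborane made from one antipode of Ipc2BOMe ((Z)-but-2-ene, KOt-Bu, n-BuLi, then BF3·OEt2). This reagent reacts at the terminus for which it is matched and gives, as its borinate, (2S,3S,4S,5S,6R)-3-(benzyloxy)-5-hydroxy-2,4,6-trimethyloct-7-enal F1 (or its mirror image; both converge on the same meso product). The antipodal reagent is then added in the same pot for the remaining terminus, and NaOH/H2O2 work-up returns 10.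

Second: step 8, the new desymmetrisation. It can fail through uncatalysed (racemic) cyclisation of the mixed anhydride or through poor discrimination of the two arms. The known-chemistry fallback sets out from diacid 14 and comes back at lactone acid 16. Free 14 is lactonised without selectivity (TsOH cat., THF, rt) to the racemate of 16, that is 16 together with its antipode (2S,3R,4S)-3-hydroxy-4-[(2S,3R,4S,5R)-4-hydroxy-3,5-dimethyl-6-oxooxan-2-yl]-2-methylpentanoic acid F2. The racemate is resolved classically by crystallising the 1-phenylethylammonium salt of 16 F3 (the amine antipode is chosen by salt screening), and acidification releases 16. The unwanted F2 in the mother liquor is saponified (LiOH, THF/H2O) back to meso 14 and recycled, so no material is lost in principle.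

Third: step 14. The olefination joins a hindered α-methyl ketophosphonate that carries a free naphthol to a lactol that carries a carboxylate, and the liberated C5 hydroxyl or the naphthoxide may add back to the enone. The fallback swaps the roles of the two termini so that C5–O stays locked in the lactone during coupling; it sets out from diacid 14 and comes back at enone acid 28. Step 8 is run with the enantiomer of BTM that gives the antipodal lactone acid F2 (also available from the resolution above). BH3·SMe2 (THF, 0 °C) reduces only the carboxylic acid to the lactone alcohol F4 (F2 with CO2H changed to CH2OH). TEMPO/PhI(OAc)2 oxidises the primary alcohol to the lactone aldehyde F5. The same Horner–Wadsworth–Emmons reaction with 27, now on a free aldehyde with no carboxylate and no free δ-hydroxyl, gives the 1,5-lactone of 28 F6 (C1 carboxyl closed on the C5 hydroxyl, 9E alkene and all stereocentres as in 28). LiOH (THF/H2O, 0 °C) then opens the lactone to 28, and steps 15 and 16 follow unchanged.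

**Further compounds**
F1 | step 5 | (2S,3S,4S,5S,6R)-3-(benzyloxy)-5-hydroxy-2,4,6-trimethyloct-7-enal (or its mirror image) | C=C[C@@H](C)[C@H](O)[C@H](C)[C@H](OCc1ccccc1)[C@H](C)C=O
F2 | step 8 | (2S,3R,4S)-3-hydroxy-4-[(2S,3R,4S,5R)-4-hydroxy-3,5-dimethyl-6-oxooxan-2-yl]-2-methylpentanoic acid (antipode of 16) | O=C1[C@H](C)[C@@H](O)[C@@H](C)[C@@H](O1)[C@@H](C)[C@@H](O)[C@H](C)C(=O)O
F3 | step 8 | 1-phenylethylammonium salt of 16 (one amine enantiomer, its configuration not encoded in the SMILES) | O=C1[C@@H](C)[C@H](O)[C@H](C)[C@H](O1)[C@H](C)[C@H](O)[C@@H](C)C(=O)[O-].CC([NH3+])c1ccccc1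
F4 | step 14 | lactone alcohol: F2 with the free carboxyl reduced to CH2OH, stereocentres as in F2 | O=C1[C@H](C)[C@@H](O)[C@@H](C)[C@@H](O1)[C@@H](C)[C@@H](O)[C@H](C)CO
F5 | step 14 | lactone aldehyde: F4 with CH2OH oxidised to CHO, stereocentres as in F2 | O=C1[C@H](C)[C@@H](O)[C@@H](C)[C@@H](O1)[C@@H](C)[C@@H](O)[C@H](C)C=O
F6 | step 14 | 1,5-lactone of 28 (C1 carboxyl closed on the C5 hydroxyl; 9E alkene and stereocentres as in 28) | C/C(=C\[C@@H](C)[C@H](O)[C@H](C)[C@@H]1OC(=O)[C@H](C)[C@@H](O)[C@H]1C)C(=O)c1c(O)c(C)cc2c(OC)ccc(OC)c12
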